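## Retrosynthetic overview

- Feature: ring A has four adjacent oxygen-bearing carbons, C5, C6, C7 and C8. They map onto the four ring carbons of dimethyl squarate, and C7 (the only free OH) is the beta-carbon C3 of the derived cyclobutenone, the one position whose alkoxy group can be swapped.
- Endgame: the target comes from its 7-O-benzyl ether by hydrogenolysis, and that ether from the chelated 5-phenol by O-methylation.
- Key disconnection C4a–C5: ring A comes from a 4-methoxy-4-(4-oxopyran-2-yl)cyclobutenone by thermal four-electron ring opening and six-electron closure of the dienylketene.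
- Bond C8–C8a: the 2-arylpyran-4-one, lithiated at C6, adds 1,2 to dimethyl squarate. O-methylation then sets the 8-OMe group, and MeO-to-BnO exchange at cyclobutenone C3 marks C7.
- Ring order: ring B and the four-membered ring are bought, ring C (the pyranone) is made first by acylation and cyclisation, and ring A is closed last.

Key step: step 6

Assumption: the target is achiral. The cyclobutenone intermediates are handled as racemates, because their single quaternary stereocentre becomes the planar carbon C8 in the key step.

## Route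

Step 1
Reactants: 1 (E)-4-methoxybut-3-en-2-one; 2 3,4-dimethoxybenzoyl chloride
Product: 4 (E)-1-(3,4-dimethoxyphenyl)-5-methoxypent-4-ene-1,3-dione, via lithium dienolate 3 (not isolated)
Conditions: 1 (2 equiv), LiN(SiMe3)2 (2 equiv), THF, −78 °C; then 2 (1 equiv), −78 °C; AcOH quench
Reagents that add atoms: none
Why: Kinetic deprotonation of the methyl ketone gives cross-conjugated dienolate 3, which is C-acylated by the acid chloride (Claisen-type acylation), while the second equivalent of 3 takes up the acidic proton of 4 so that double acylation is avoided; no stereocentre is formed.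

Step 2
Reactants: 4 (E)-1-(3,4-dimethoxyphenyl)-5-methoxypent-4-ene-1,3-dione
Product: 5 2-(3,4-dimethoxyphenyl)-4H-pyran-4-one
Conditions: CF3CO2H, PhMe, rt
Reagents that add atoms: none
Why: In an acid-catalysed intramolecular oxa-Michael addition–elimination, the enol oxygen of the aroyl ketone adds to the methoxy-bearing enone carbon (6-endo-trig) and methanol is lost, which is the standard closure of acylated methoxybutenones to gamma-pyrones and forms ring C.

Step 3
Reactants: 5 2-(3,4-dimethoxyphenyl)-4H-pyran-4-one; 6 dimethyl squarate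
Product: 8 rac-4-[6-(3,4-dimethoxyphenyl)-4-oxo-4H-pyran-2-yl]-4-hydroxy-2,3-dimethoxycyclobut-2-en-1-one, via 6-lithiopyranone 7 (not isolated)
Conditions: lithium 2,2,6,6-tetramethylpiperidide (1.05 equiv, from 2,2,6,6-tetramethylpiperidine and n-BuLi, THF, 0 °C), slow addition of 5, THF, −78 °C, 15 min; then 6 (1.2 equiv), THF, −78 °C; AcOH quench at −78 °C
Reagents that add atoms: none
Why: This is vinylic deprotonation beside a ring oxygen followed by 1,2-addition of the sp2 organolithium to one of the two equivalent squarate carbonyls (the standard entry to 4-substituted 4-hydroxycyclobutenones): C6–H is the only C–H next to O1 and the most acidic one of a gamma-pyrone (the site of base-catalysed H/D exchange and of chromone lithiation), the hindered amide does not add to the enone, slow addition to the base keeps free 5 away from 7, and the new quaternary carbon forms as a racemate that is erased in step 6.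

Step 4
Reactants: 8 rac-4-[6-(3,4-dimethoxyphenyl)-4-oxo-4H-pyran-2-yl]-4-hydroxy-2,3-dimethoxycyclobut-2-en-1-one
Product: 9 rac-4-[6-(3,4-dimethoxyphenyl)-4-oxo-4H-pyran-2-yl]-2,3,4-trimethoxycyclobut-2-en-1-one
Conditions: MeI (10 equiv), Ag2O (1.5 equiv), 4 Å MS, MeCN, rt, dark
Reagents that add atoms: iodomethane, CI
Why: Purdie methylation (Ag2O-promoted O-alkylation) is the usual way to cap squarate-derived tertiary cyclobutenols without a free alkoxide that could open the strained ring, and it installs both the future 8-OMe group and the donor that steers the ring opening in step 6.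

Step 5
Reactants: 9 rac-4-[6-(3,4-dimethoxyphenyl)-4-oxo-4H-pyran-2-yl]-2,3,4-trimethoxycyclobut-2-en-1-one; 10 benzyl alcohol
Product: 11 rac-3-benzyloxy-4-[6-(3,4-dimethoxyphenyl)-4-oxo-4H-pyran-2-yl]-2,4-dimethoxycyclobut-2-en-1-one
Conditions: 10 (5 equiv), LiOt-Bu (0.2 equiv), 4 Å MS, THF, −20 to 0 °C; AcOH quench
Reagents that add atoms: none
Why: In this vinylogous transesterification by addition–elimination (as in the alcohol exchange of squarate esters), benzyloxide can add productively only at C3, the carbon beta to the ring carbonyl, because C2 is the electron-rich alpha-carbon, C4 is a saturated tertiary ether and the aryl ethers are inert; loss of methoxide gives 11, the excess of 10 and uptake of methanol by the sieves shift the equilibrium, and low temperature with catalytic base spares the ring carbonyl and the pyranone.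

Step 6
Reactants: 11 rac-3-benzyloxy-4-[6-(3,4-dimethoxyphenyl)-4-oxo-4H-pyran-2-yl]-2,4-dimethoxycyclobut-2-en-1-one
Product: 14 7-benzyloxy-5-hydroxy-6,8,3',4'-tetramethoxyflavone, via (Z)-dienylketene 12 (not isolated), via ring-A cyclohexadienone 13 (not isolated)
Conditions: PhMe (0.02 M, degassed), 110 °C, Ar
Reagents that add atoms: none
Why: Proposed new method: heating breaks the C1–C4 bond of the cyclobutenone (flavone C5–C8) in a conrotatory four-electron opening, and torquoselectivity sends the donor 4-methoxy group outward and the pyranyl group inward, so that in (Z)-dienylketene 12 the ketene carbon lies next to the pyranone C2=C3 bond (flavone C8a=C4a). A disrotatory six-electron electrocyclisation then joins the electrophilic ketene carbon C5 to C4a, the nucleophilic alpha-carbon of the pyranone (beta-carbon of its O1–C8a=C4a enol ether and the site of electrophilic substitution in gamma-pyrones), and closes six-membered ring A as dienone 13. The C4a–H of 13 sits between two carbonyl groups and should move to the C5 oxygen at once, which aromatises ring A, restores the chromone and leaves the 5-OH hydrogen-bonded to the C4 carbonyl as a thermodynamic sink. The closest known reaction type is the Moore-type benzannulation of 4-aryl-, 4-heteroaryl- and 4-alkenyl-4-alkoxycyclobutenones to 4-alkoxyphenols, and the new element is a 4-oxopyran-2-yl group as the alkenyl arm, whose low aromaticity should make it behave as a cyclic alkoxyalkene rather than as an arene. No stereocentre is created, since the racemic quaternary carbon becomes planar C8 and the transient C4a centre of 13 is lost on enolisation. The step needs inward rotation of the pyranyl group (secured by the 4-OMe donor, and a wrongly opened ketene can only re-close because no free OH can trap it) and closure at carbon rather than at the ring oxygen (only C4a gives a neutral six-membered ring), while the oxygen pattern is fixed beforehand because cyclobutenone C1, C2, C3 and C4 become C5, C6, C7 and C8.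

Step 7
Reactants: 14 7-benzyloxy-5-hydroxy-6,8,3',4'-tetramethoxyflavone
Product: 15 7-benzyloxy-5,6,8,3',4'-pentamethoxyflavone
Conditions: MeI (5 equiv), K2CO3 (3 equiv), DMF, 50 °C
Reagents that add atoms: iodomethane, CI
Why: In this Williamson ether synthesis the chelated 5-OH is the only free hydroxyl group, and excess reagent with gentle warming is the normal way to methylate 5-hydroxyflavones; the benzyl ether and the chromone are inert to carbonate.

Step 8
Reactants: 15 7-benzyloxy-5,6,8,3',4'-pentamethoxyflavone
Product: 16 7-hydroxy-5,6,8,3',4'-pentamethoxyflavone (target)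
Conditions: H2 (1 atm), 10% Pd/C, EtOAc–MeOH, rt
Reagents that add atoms: none
Why: Catalytic hydrogenolysis cleaves only the benzylic C–O bond of the aryl benzyl ether, while the five methyl ethers and the conjugated C2=C3 bond of the flavone persist at one atmosphere if the reaction is stopped when 15 is consumed.

## Compound list

1 | (E)-4-methoxybut-3-en-2-one | CO/C=C/C(C)=O | starting material
2 | 3,4-dimethoxybenzoyl chloride | COc1ccc(C(=O)Cl)cc1OC | starting material
3 | lithium dienolate of 1, lithium (E)-4-methoxybuta-1,3-dien-2-olate | C=C(O[Li])/C=C/OC | intermediate (not isolated)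
4 | (E)-1-(3,4-dimethoxyphenyl)-5-methoxypent-4-ene-1,3-dione | CO/C=C/C(=O)CC(=O)c1ccc(OC)c(OC)c1 | intermediate
5 | 2-(3,4-dimethoxyphenyl)-4H-pyran-4-one | COc1ccc(-c2cc(=O)cco2)cc1OC | intermediate
6 | dimethyl squarate (3,4-dimethoxycyclobut-3-ene-1,2-dione) | COC1=C(OC)C(=O)C1=O | starting material
7 | 2-(3,4-dimethoxyphenyl)-6-lithio-4H-pyran-4-one | [Li]c1cc(=O)cc(-c2ccc(OC)c(OC)c2)o1 | intermediate (not isolated)
8 | rac-4-[6-(3,4-dimethoxyphenyl)-4-oxo-4H-pyran-2-yl]-4-hydroxy-2,3-dimethoxycyclobut-2-en-1-one | COC1=C(OC)C(O)(c2cc(=O)cc(-c3ccc(OC)c(OC)c3)o2)C1=O | intermediate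
9 | rac-4-[6-(3,4-dimethoxyphenyl)-4-oxo-4H-pyran-2-yl]-2,3,4-trimethoxycyclobut-2-en-1-one | COC1=C(OC)C(OC)(c2cc(=O)cc(-c3ccc(OC)c(OC)c3)o2)C1=O | intermediate
10 | benzyl alcohol | OCc1ccccc1 | starting material
11 | rac-3-benzyloxy-4-[6-(3,4-dimethoxyphenyl)-4-oxo-4H-pyran-2-yl]-2,4-dimethoxycyclobut-2-en-1-one | COC1=C(OCc2ccccc2)C(OC)(c2cc(=O)cc(-c3ccc(OC)c(OC)c3)o2)C1=O | intermediate (key-step precursor)
12 | (Z)-3-benzyloxy-4-[6-(3,4-dimethoxyphenyl)-4-oxo-4H-pyran-2-yl]-2,4-dimethoxybuta-1,3-dien-1-one (dienylketene) | O=C=C(OC)/C(OCc1ccccc1)=C(/OC)c1cc(=O)cc(-c2ccc(OC)c(OC)c2)o1 | intermediate (not isolated)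
13 | 7-benzyloxy-2-(3,4-dimethoxyphenyl)-6,8-dimethoxy-4aH-chromene-4,5-dione (racemic at C4a) | COc1ccc(C2=CC(=O)C3C(=O)C(OC)=C(OCc4ccccc4)C(OC)=C3O2)cc1OC | intermediate (not isolated)
14 | 7-benzyloxy-5-hydroxy-6,8,3',4'-tetramethoxyflavone | COc1ccc(-c2cc(=O)c3c(O)c(OC)c(OCc4ccccc4)c(OC)c3o2)cc1OC | intermediate (key-step product)
15 | 7-benzyloxy-5,6,8,3',4'-pentamethoxyflavone | COc1ccc(-c2cc(=O)c3c(OC)c(OC)c(OCc4ccccc4)c(OC)c3o2)cc1OC | intermediate
16 | 7-hydroxy-5,6,8,3',4'-pentamethoxyflavone | COc1ccc(-c2cc(=O)c3c(OC)c(OC)c(O)c(OC)c3o2)cc1OC | target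

Total step count: 8. Longest linear sequence: 8 steps (from 1 and 2 to 16).

## Steps most likely to fail

**Step 6.** The ketene may close too slowly onto the electron-poor, cross-conjugated C8a=C4a bond. Ring opening would then simply reverse, or the ketene would be lost by dimerisation or by acylating phenol already formed.

The fallback closes ring A on a plain enol-ether arm, a known type of arm for this benzannulation, and builds ring C afterwards by classical flavone chemistry. It sets out from 6 and returns at 15.

- Methyl vinyl ether and t-BuLi (THF, −78 to 0 °C) give 1-methoxyvinyllithium F1. This adds to 6 at −78 °C (AcOH quench) to give rac-4-hydroxy-2,3-dimethoxy-4-(1-methoxyvinyl)cyclobut-2-en-1-one F2.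
- MeI/Ag2O gives rac-2,3,4-trimethoxy-4-(1-methoxyvinyl)cyclobut-2-en-1-one F3. Exchange with 10 as in step 5 gives rac-3-benzyloxy-2,4-dimethoxy-4-(1-methoxyvinyl)cyclobut-2-en-1-one F4.
- Heating in toluene effects the established 4-alkenylcyclobutenone benzannulation to 3-benzyloxy-2,4,5-trimethoxyphenol F5.
- The single free ring position of F5 is acetylated (Ac2O, BF3·OEt2, Fries/Friedel–Crafts) to give 1-(4-benzyloxy-2-hydroxy-3,5,6-trimethoxyphenyl)ethan-1-one F6.
- Esterification with 2 (K2CO3, acetone) gives 2-acetyl-5-benzyloxy-3,4,6-trimethoxyphenyl 3,4-dimethoxybenzoate F7.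
- Baker–Venkataraman rearrangement (KOH, pyridine) gives 1-(4-benzyloxy-2-hydroxy-3,5,6-trimethoxyphenyl)-3-(3,4-dimethoxyphenyl)propane-1,3-dione F8. Cyclodehydration (p-TsOH, PhMe, 80 °C) then gives 15.

**Step 3.** Deprotonation may compete at the carbons next to the pyranone carbonyl, followed by ring fragmentation, or the lithiated pyranone may attack pyranone that is not yet deprotonated.

The fallback separates metalation from carbon–carbon bond formation. It sets out from 5 and returns at 8.

- Zincation with TMPZnCl·LiCl in THF uses a base class known to metalate chromones beside the ring oxygen, and its carbon–zinc products do not self-condense. It gives [6-(3,4-dimethoxyphenyl)-4-oxo-4H-pyran-2-yl]zinc chloride F9.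
- Iodolysis (I2) gives 2-(3,4-dimethoxyphenyl)-6-iodo-4H-pyran-4-one F10, which can be freed of any positional isomer by chromatography.
- Iodine–magnesium exchange with i-PrMgCl·LiCl at −78 °C, with no base present, gives [6-(3,4-dimethoxyphenyl)-4-oxo-4H-pyran-2-yl]magnesium chloride F11.
- F11 is added to 6 at −78 °C and quenched with AcOH to give 8.

**Step 5.** The exchange is an equilibrium and may stall. Long exposure to alkoxide may also allow attack at the ring carbonyl with cleavage of the strained ring, or reversible opening of the pyranone.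

The fallback replaces the equilibrium by an irreversible saponification followed by O-alkylation. It sets out from 9 and returns at 11.

- LiOH (1.0 equiv, THF–H2O, 0 °C) adds at C3 and expels methoxide. The resulting vinylogous carboxylate is no longer electrophilic, so the product protects itself. Careful acidification gives rac-4-[6-(3,4-dimethoxyphenyl)-4-oxo-4H-pyran-2-yl]-3-hydroxy-2,4-dimethoxycyclobut-2-en-1-one F12.
- Mitsunobu O-alkylation with 10 (PPh3, DIAD, THF, 0 °C) gives 11.
- The two oxygens of the 1,3-dione enolate are related by the mirror plane through C2 and C4, so alkylation at either one gives the same racemate and no regiochemical issue arises.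

## Further compounds

F1 | step 6 | 1-methoxyvinyllithium | [Li]C(=C)OC
F2 | step 6 | rac-4-hydroxy-2,3-dimethoxy-4-(1-methoxyvinyl)cyclobut-2-en-1-one | COC1=C(OC)C(O)(C(=C)OC)C1=O
F3 | step 6 | rac-2,3,4-trimethoxy-4-(1-methoxyvinyl)cyclobut-2-en-1-one | COC1=C(OC)C(OC)(C(=C)OC)C1=O
F4 | step 6 | rac-3-benzyloxy-2,4-dimethoxy-4-(1-methoxyvinyl)cyclobut-2-en-1-one | COC1=C(OCc2ccccc2)C(OC)(C(=C)OC)C1=O
F5 | step 6 | 3-benzyloxy-2,4,5-trimethoxyphenol | COc1cc(O)c(OC)c(OCc2ccccc2)c1OC
F6 | step 6 | 1-(4-benzyloxy-2-hydroxy-3,5,6-trimethoxyphenyl)ethan-1-one | CC(=O)c1c(O)c(OC)c(OCc2ccccc2)c(OC)c1OC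
F7 | step 6 | 2-acetyl-5-benzyloxy-3,4,6-trimethoxyphenyl 3,4-dimethoxybenzoate | CC(=O)c1c(OC(=O)c2ccc(OC)c(OC)c2)c(OC)c(OCc2ccccc2)c(OC)c1OC
F8 | step 6 | 1-(4-benzyloxy-2-hydroxy-3,5,6-trimethoxyphenyl)-3-(3,4-dimethoxyphenyl)propane-1,3-dione | COc1ccc(C(=O)CC(=O)c2c(O)c(OC)c(OCc3ccccc3)c(OC)c2OC)cc1OC
F9 | step 3 | [6-(3,4-dimethoxyphenyl)-4-oxo-4H-pyran-2-yl]zinc chloride | Cl[Zn]c1cc(=O)cc(-c2ccc(OC)c(OC)c2)o1
F10 | step 3 | 2-(3,4-dimethoxyphenyl)-6-iodo-4H-pyran-4-one | COc1ccc(-c2cc(=O)cc(I)o2)cc1OC
F11 | step 3 | [6-(3,4-dimethoxyphenyl)-4-oxo-4H-pyran-2-yl]magnesium chloride | Cl[Mg]c1cc(=O)cc(-c2ccc(OC)c(OC)c2)o1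
F12 | step 5 | rac-4-[6-(3,4-dimethoxyphenyl)-4-oxo-4H-pyran-2-yl]-3-hydroxy-2,4-dimethoxycyclobut-2-en-1-one | COC1=C(O)C(OC)(c2cc(=O)cc(-c3ccc(OC)c(OC)c3)o2)C1=O
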